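**Plan**
- Retrosynthesis cuts O1–C2 (ring C, closed by oxa-Michael addition and dehydrogenation) and C4–C4a, which separates ring A from a ring B cinnamaldehyde.
- Enabling feature: ring A carries oxygen on C5, C6, C7 and C8a, the pattern of 2,6-dimethoxy-1,4-benzoquinone at the hydroquinone level; its two equivalent C–H carbons become C4a and C8.
- Forward: the ring B enal is built from 3,4,5-trimethoxyphenol (ortho-formylation, pivalate, two-carbon Wittig), then its acyl radical is joined to the quinone under visible light to form C4–C4a.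
- The non-chelated C6 hydroxyl is then methylated, ring C is closed and aromatised with I2/DMSO, and the 5-OMe and the pivalate are cleaved.
- The target is achiral, so no stereocentre has to be set; the E geometry of the enal comes from the stabilised ylide and disappears when ring C becomes aromatic.

Key step: step 4

Assumption: any Z-enone formed by photoisomerisation in step 4 converges to the same flavone in step 6, so the enone is drawn as E throughout.

**Route**

Step 1
Reactants: 1 3,4,5-trimethoxyphenol; 2 paraformaldehyde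
Product: 4 6-hydroxy-2,3,4-trimethoxybenzaldehyde, via salicyl alcohol 3 (not isolated)
Conditions: MgCl2, Et3N, (CH2O)n, MeCN, reflux; then 1 M HCl
Reagents that add atoms: paraformaldehyde 2 (reacts as formaldehyde), C=O
Why: Casnati–Skattebøl ortho-formylation, in which the magnesium phenoxide of 1 is hydroxymethylated at the ortho carbon to salicyl alcohol 3 and the magnesium alkoxide of 3 passes a hydride to a second formaldehyde; both ortho positions of 1 are equivalent, so only one aldehyde can result.

Step 2
Reactants: 4 6-hydroxy-2,3,4-trimethoxybenzaldehyde; 5 pivaloyl chloride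
Product: 6 2-formyl-3,4,5-trimethoxyphenyl pivalate
Conditions: PivCl, Et3N, DMAP (cat.), CH2Cl2, 0 °C to rt
Reagents that add atoms: pivaloyl chloride 5, CC(C)(C)C(=O)Cl
Why: DMAP-catalysed O-acylation of a phenol with an acid chloride; the pivalate masks the phenol, which would otherwise close onto the later enal and enone, and it offers no weak C–H bond to the excited quinone of step 4.

Step 3
Reactants: 6 2-formyl-3,4,5-trimethoxyphenyl pivalate; 7 (triphenylphosphoranylidene)acetaldehyde
Product: 8 3,4,5-trimethoxy-2-[(E)-3-oxoprop-1-enyl]phenyl pivalate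
Conditions: Ph3P=CHCHO (1.2 equiv), toluene, 90 °C
Reagents that add atoms: (triphenylphosphoranylidene)acetaldehyde 7, O=CC=P(c1ccccc1)(c1ccccc1)c1ccccc1
Why: Wittig olefination with the formyl-stabilised ylide, E-selective as is usual for stabilised ylides, with only a small excess of ylide so that a second homologation of the product enal is limited.

Step 4
Reactants: 8 3,4,5-trimethoxy-2-[(E)-3-oxoprop-1-enyl]phenyl pivalate; 9 2,6-dimethoxy-1,4-benzoquinone
Product: 11 2-[(E)-3-(3,6-dihydroxy-2,4-dimethoxyphenyl)-3-oxoprop-1-enyl]-3,4,5-trimethoxyphenyl pivalate, via keto tautomer 10 (not isolated)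
Conditions: 9 (2 equiv), 450 nm LEDs, degassed PhCF3/MeCN, 20 °C, argon
Reagents that add atoms: none
Why: Blue light excites only the quinone, whose triplet abstracts the weak formyl hydrogen of 8 to give a semiquinone and a conjugated acyl radical (which cannot lose CO, since a vinyl radical would result); this nucleophilic radical bonds to an unsubstituted ring carbon of 9, and hydrogen return gives keto tautomer 10, which enolises to the aromatic acylhydroquinone 11. The closest known reaction type is the photo-Friedel–Crafts acylation of 1,4-quinones with aldehydes, which has been applied to aliphatic, aromatic and α,β-unsaturated aldehydes. No ring is closed and no stereocentre is created; one C–C bond, the later C4–C4a, is formed in an addition that releases no co-product. Site selectivity on the quinone is needed and follows from its mirror plane: the two C–H carbons are equivalent and the methoxy-bearing carbons are blocked, so the acyl group must end up between one OH and one OMe. Chemoselectivity for the formyl C–H is needed and is secured by the pivalate (no weak C–H, and a weaker donor than a free or alkylated phenol, which limits electron-transfer quenching by ring B) and by the electron-poor enal C=C, a poor partner for oxetane formation. Excess 9 should not oxidise 11, because the acyl group makes 11 the harder hydroquinone to oxidise.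

Step 5
Reactants: 11 2-[(E)-3-(3,6-dihydroxy-2,4-dimethoxyphenyl)-3-oxoprop-1-enyl]-3,4,5-trimethoxyphenyl pivalate; 12 iodomethane
Product: 13 2-[(E)-3-(6-hydroxy-2,3,4-trimethoxyphenyl)-3-oxoprop-1-enyl]-3,4,5-trimethoxyphenyl pivalate
Conditions: MeI (1.1 equiv), K2CO3 (1.1 equiv), acetone, 40 °C, argon
Reagents that add atoms: iodomethane 12, CI
Why: Williamson O-methylation in which the hydroxyl destined to become O1 is held in a hydrogen bond to the ketone and stays unreacted, as in the classical partial methylation of 2,5-dihydroxyacetophenones; the aryl pivalate is inert to K2CO3 in acetone, and any flavanone formed by early oxa-Michael closure converges in step 6.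

Step 6
Reactants: 13 2-[(E)-3-(6-hydroxy-2,3,4-trimethoxyphenyl)-3-oxoprop-1-enyl]-3,4,5-trimethoxyphenyl pivalate
Product: 15 3,4,5-trimethoxy-2-(5,6,7-trimethoxy-4-oxo-4H-chromen-2-yl)phenyl pivalate, via flavanone 14 (not isolated)
Conditions: I2 (10 mol%), DMSO, 130 °C
Reagents that add atoms: none
Why: Iodine-catalysed oxidative cyclisation of a 2'-hydroxychalcone in DMSO, in which 6-endo-trig oxa-Michael addition of the chelated hydroxyl gives flavanone 14 and iodine dehydrogenates C2–C3 with DMSO as terminal oxidant; only one hydroxyl is free, so a single flavone can form.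

Step 7
Reactants: 15 3,4,5-trimethoxy-2-(5,6,7-trimethoxy-4-oxo-4H-chromen-2-yl)phenyl pivalate
Product: 17 2-(5-hydroxy-6,7-dimethoxy-4-oxo-4H-chromen-2-yl)-3,4,5-trimethoxyphenyl pivalate, via boron chelate 16 (not isolated)
Conditions: BCl3 (1.5 equiv), CH2Cl2, −78 to 0 °C; then H2O
Reagents that add atoms: none
Why: Chelation-controlled aryl methyl ether cleavage, in which BCl3 bridges the C4 carbonyl and the peri C5 methoxy oxygen, chloride removes that methyl to give boron chelate 16, and water hydrolyses it; the other five methoxy groups have no neighbouring carbonyl, and the pivalate is inert at 0 °C.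

Step 8
Reactants: 17 2-(5-hydroxy-6,7-dimethoxy-4-oxo-4H-chromen-2-yl)-3,4,5-trimethoxyphenyl pivalate
Product: 18 5,6'-dihydroxy-6,7,2',3',4'-pentamethoxyflavone
Conditions: K2CO3 (2 equiv), degassed MeOH, rt, argon; then sat. aq. NH4Cl
Reagents that add atoms: none
Why: Base-mediated methanolysis (transesterification) of an aryl ester, which proceeds at room temperature because the phenoxide is a good leaving group and is mild enough to leave the pyrone ring closed.

**Compound list**

1 | 3,4,5-trimethoxyphenol | COc1cc(O)cc(OC)c1OC | starting material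
2 | paraformaldehyde (formaldehyde source) | C=O | starting material
3 | salicyl alcohol: 2-(hydroxymethyl)-3,4,5-trimethoxyphenol (as its magnesium salt in the flask) | COc1cc(O)c(CO)c(OC)c1OC | intermediate
4 | 6-hydroxy-2,3,4-trimethoxybenzaldehyde | COc1cc(O)c(C=O)c(OC)c1OC | intermediate
5 | pivaloyl chloride | CC(C)(C)C(=O)Cl | starting material
6 | 2-formyl-3,4,5-trimethoxyphenyl pivalate | COc1cc(OC(=O)C(C)(C)C)c(C=O)c(OC)c1OC | intermediate
7 | (triphenylphosphoranylidene)acetaldehyde | O=CC=P(c1ccccc1)(c1ccccc1)c1ccccc1 | starting material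
8 | 3,4,5-trimethoxy-2-[(E)-3-oxoprop-1-enyl]phenyl pivalate | COc1cc(OC(=O)C(C)(C)C)c(/C=C/C=O)c(OC)c1OC | intermediate
9 | 2,6-dimethoxy-1,4-benzoquinone | COC1=CC(=O)C=C(OC)C1=O | starting material
10 | keto tautomer: 2-[(E)-3-(5-hydroxy-4,6-dimethoxy-2-oxocyclohexa-3,5-dien-1-yl)-3-oxoprop-1-enyl]-3,4,5-trimethoxyphenyl pivalate (racemic at the ring sp3 carbon) | COc1cc(OC(=O)C(C)(C)C)c(/C=C/C(=O)C2C(=O)C=C(OC)C(O)=C2OC)c(OC)c1OC | intermediate
11 | 2-[(E)-3-(3,6-dihydroxy-2,4-dimethoxyphenyl)-3-oxoprop-1-enyl]-3,4,5-trimethoxyphenyl pivalate | COc1cc(OC(=O)C(C)(C)C)c(/C=C/C(=O)c2c(O)cc(OC)c(O)c2OC)c(OC)c1OC | intermediate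
12 | iodomethane | CI | starting material
13 | 2-[(E)-3-(6-hydroxy-2,3,4-trimethoxyphenyl)-3-oxoprop-1-enyl]-3,4,5-trimethoxyphenyl pivalate | COc1cc(OC(=O)C(C)(C)C)c(/C=C/C(=O)c2c(O)cc(OC)c(OC)c2OC)c(OC)c1OC | intermediate
14 | flavanone: 3,4,5-trimethoxy-2-(5,6,7-trimethoxy-4-oxochroman-2-yl)phenyl pivalate (racemic) | COc1cc(OC(=O)C(C)(C)C)c(C2CC(=O)c3c(OC)c(OC)c(OC)cc3O2)c(OC)c1OC | intermediate
15 | 3,4,5-trimethoxy-2-(5,6,7-trimethoxy-4-oxo-4H-chromen-2-yl)phenyl pivalate | COc1cc(OC(=O)C(C)(C)C)c(-c2cc(=O)c3c(OC)c(OC)c(OC)cc3o2)c(OC)c1OC | intermediate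
16 | boron chelate: 2-[5-(dichloroboranyloxy)-6,7-dimethoxy-4-oxo-4H-chromen-2-yl]-3,4,5-trimethoxyphenyl pivalate (boron also bound to the C4 carbonyl oxygen) | COc1cc(OC(=O)C(C)(C)C)c(-c2cc(=O)c3c(OB(Cl)Cl)c(OC)c(OC)cc3o2)c(OC)c1OC | intermediate
17 | 2-(5-hydroxy-6,7-dimethoxy-4-oxo-4H-chromen-2-yl)-3,4,5-trimethoxyphenyl pivalate | COc1cc(OC(=O)C(C)(C)C)c(-c2cc(=O)c3c(O)c(OC)c(OC)cc3o2)c(OC)c1OC | intermediate
18 | 5,6'-dihydroxy-6,7,2',3',4'-pentamethoxyflavone, i.e. 5-hydroxy-2-(6-hydroxy-2,3,4-trimethoxyphenyl)-6,7-dimethoxy-4H-chromen-4-one | COc1cc(O)c(-c2cc(=O)c3c(O)c(OC)c(OC)cc3o2)c(OC)c1OC | target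

**Step count**

Total steps: 8. Longest linear sequence: 8 steps (1 to 18); quinone 9 is commercial and enters at step 4.

**Steps most likely to fail**

1. Step 4. The excited quinone may be quenched by electron transfer from the electron-rich ring B or by the enone product. The acyl radical may also couple at the semiquinone oxygen instead of at carbon, or the triplet may add across the enal C=C, so that C-acylation does not proceed cleanly. The fallback makes the same C4–C4a bond with reversed polarity, ring A as the nucleophile; it sets out from 1 and 8 and returns at 13, so step 5 is no longer needed. Phenol 1 would be protected with MOMCl/i-Pr2NEt in CH2Cl2 as 5-(methoxymethoxy)-1,2,3-trimethoxybenzene F1. Directed ortho-lithiation (n-BuLi, THF, 0 °C) between the OMOM and OMe groups would give [6-(methoxymethoxy)-2,3,4-trimethoxyphenyl]lithium F2. This would add 1,2 to enal 8 at −78 °C to give racemic 2-[(E)-3-hydroxy-3-[6-(methoxymethoxy)-2,3,4-trimethoxyphenyl]prop-1-enyl]-3,4,5-trimethoxyphenyl pivalate F3. MnO2 in CH2Cl2 would oxidise this allylic, benzylic alcohol to 2-[(E)-3-[6-(methoxymethoxy)-2,3,4-trimethoxyphenyl]-3-oxoprop-1-enyl]-3,4,5-trimethoxyphenyl pivalate F4. HCl in MeOH at 40 °C would remove the MOM group to give chalcone 13, from which steps 6 to 8 follow unchanged.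

2. Step 3. Olefination of the di-ortho-substituted, electron-rich aldehyde may be slow, and the less hindered product enal may react with the ylide a second time (over-homologation to the dienal). The fallback forms the aryl–vinyl bond by a Heck reaction; it sets out from 1 and returns at 8. Phenol 1 would be iodinated with NIS in MeCN at 0 °C to 2-iodo-3,4,5-trimethoxyphenol F5. Acylation with PivCl, Et3N and DMAP would give 2-iodo-3,4,5-trimethoxyphenyl pivalate F6. Coupling with acrolein under Jeffery conditions (Pd(OAc)2, n-Bu4NCl, NaHCO3, DMF, 60 °C) would deliver the E-enal 8 directly.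

3. Step 5. Methylation may also reach the chelated hydroxyl, which would block ring closure, or the hydroquinone anion may be oxidised by air to the acylquinone before it is alkylated. The fallback closes ring C first, so that no choice between two hydroxyls remains; it sets out from 11 and returns at 15. Treatment of 11 with I2 (cat.) in DMSO at 130 °C would give 2-(6-hydroxy-5,7-dimethoxy-4-oxo-4H-chromen-2-yl)-3,4,5-trimethoxyphenyl pivalate F7, in which the chelated hydroxyl has become O1. Its one remaining phenol would then be methylated with MeI/K2CO3 in acetone to give 15.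

**Further compounds**

F1 | step 4 | 5-(methoxymethoxy)-1,2,3-trimethoxybenzene | COCOc1cc(OC)c(OC)c(OC)c1
F2 | step 4 | [6-(methoxymethoxy)-2,3,4-trimethoxyphenyl]lithium | [Li]c1c(OCOC)cc(OC)c(OC)c1OC
F3 | step 4 | 2-[(E)-3-hydroxy-3-[6-(methoxymethoxy)-2,3,4-trimethoxyphenyl]prop-1-enyl]-3,4,5-trimethoxyphenyl pivalate (racemic) | COCOc1cc(OC)c(OC)c(OC)c1C(O)/C=C/c1c(OC(=O)C(C)(C)C)cc(OC)c(OC)c1OC
F4 | step 4 | 2-[(E)-3-[6-(methoxymethoxy)-2,3,4-trimethoxyphenyl]-3-oxoprop-1-enyl]-3,4,5-trimethoxyphenyl pivalate | COCOc1cc(OC)c(OC)c(OC)c1C(=O)/C=C/c1c(OC(=O)C(C)(C)C)cc(OC)c(OC)c1OC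
F5 | step 3 | 2-iodo-3,4,5-trimethoxyphenol | COc1cc(O)c(I)c(OC)c1OC
F6 | step 3 | 2-iodo-3,4,5-trimethoxyphenyl pivalate | COc1cc(OC(=O)C(C)(C)C)c(I)c(OC)c1OC
F7 | step 5 | 2-(6-hydroxy-5,7-dimethoxy-4-oxo-4H-chromen-2-yl)-3,4,5-trimethoxyphenyl pivalate | COc1cc(OC(=O)C(C)(C)C)c(-c2cc(=O)c3c(OC)c(O)c(OC)cc3o2)c(OC)c1OC
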